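**Plan**
1. Cuts: the butanoate C–O bond at the C6 benzylic carbon, the acetate C–O bond at the C4 benzylic carbon and the C–Cl bond of the C5 arm go back to a C4 methyl ester and a cyclic ether joining C5–CH2CH2 to C6–CH2 (indane numbering, C2 gem-dimethyl, C7 H). Then the arene bonds C7a–C3a and C5–C4 are cut, then the enoate C=C, the furan–chain bond and the pyran C–O bond.
2. Enabling feature: with the C5 and C6 arms closed as an isochroman, C5, C6, C7 and C7a are the four carbons of a dihydropyran-fused furan, and C1–C2(Me)2–C3 is a three-carbon tether to an acrylate that supplies C3a and C4.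
3. Forward order: the dihydropyran-fused furan comes first (lateral hydroxymethylation of 2-methyl-3-furoic acid, lactone, diol, ether). The chain is joined at the free furan α-carbon and finished by cross-metathesis. The cyclopentane and the benzene ring then form together. Last, the oxygen ring is moved onto the C4 ester as a lactone, opened to the chloroethyl arm, and the two benzylic carbons are esterified in turn.
4. Stereochemistry: the target has no stereocentre. The E enoate geometry and the centres of the carbinol and the cycloadduct are transient and are erased.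

Key step: step 7

Remark: racemic intermediates are drawn without configuration or, for the cycloadduct and the dienol, as one enantiomer of the expected relative configuration. Formaldehyde gas is generated by cracking paraformaldehyde, and LiN(iPr)2 is used as the purchased solution.

**Step 1**
Reactants: 1 2-methylfuran-3-carboxylic acid; 2 formaldehyde
Product: 5 6,7-dihydro-4H-furo[3,2-c]pyran-4-one, via lithium 2-(lithiomethyl)furan-3-carboxylate 3 (not isolated), via 2-(2-hydroxyethyl)furan-3-carboxylic acid 4 (not isolated)
Conditions: LiN(iPr)2 (2.2 equiv), THF, −78 °C; CH2O (g), −78 → 0 °C; aq. HCl; then TsOH·H2O (cat.), toluene, 80 °C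
Reagents that add atoms: none
Why: Two equivalents of amide base should give the carboxylate/lateral carbanion dianion (lateral lithiation of the methyl group, vinylogously activated by the carboxylate), its aldol-type addition to formaldehyde installs the CH2OH carbon, and acid closes the δ-hydroxy acid to the six-membered lactone (lactonisation).

**Step 2**
Reactants: 5 6,7-dihydro-4H-furo[3,2-c]pyran-4-one
Product: 6 2-[3-(hydroxymethyl)furan-2-yl]ethanol
Conditions: LiAlH4, THF, 0 °C → rt
Reagents that add atoms: none
Why: LiAlH4 reduction of a lactone to the diol is general, and the furan ring is inert to hydride.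

**Step 3**
Reactants: 6 2-[3-(hydroxymethyl)furan-2-yl]ethanol
Product: 7 6,7-dihydro-4H-furo[3,2-c]pyran
Conditions: PPh3, DIAD, THF, 0 °C → rt
Reagents that add atoms: none
Why: In a Mitsunobu cyclodehydration one hydroxyl is activated as its oxyphosphonium salt and displaced by the other in a 6-exo-tet closure, either choice of activated hydroxyl gives the same ether, and no acid is present to harm the furan.

**Step 4**
Reactants: 7 6,7-dihydro-4H-furo[3,2-c]pyran; 8 2,2-dimethylpent-4-enal
Product: 10 1-(6,7-dihydro-4H-furo[3,2-c]pyran-2-yl)-2,2-dimethylpent-4-en-1-ol (racemic), via 2-lithio-6,7-dihydro-4H-furo[3,2-c]pyran 9 (not isolated)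
Conditions: n-BuLi, THF, −78 → 0 °C; then 8, −78 °C; H2O
Reagents that add atoms: none
Why: n-BuLi should deprotonate the only free furan α-position (α-lithiation of a furan), and the 2-furyllithium adds to the non-enolisable neopentyl aldehyde (1,2-addition of an organolithium) to give a racemic carbinol whose stereocentre is removed in the next step.

**Step 5**
Reactants: 10 1-(6,7-dihydro-4H-furo[3,2-c]pyran-2-yl)-2,2-dimethylpent-4-en-1-ol
Product: 11 2-(2,2-dimethylpent-4-en-1-yl)-6,7-dihydro-4H-furo[3,2-c]pyran
Conditions: Et3SiH, TFA, CH2Cl2, −40 → 0 °C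
Reagents that add atoms: none
Why: Ionic hydrogenation, in which TFA ionises the 2-furylcarbinol to a furan-stabilised cation that takes hydride from Et3SiH, while the isolated terminal alkene and the less ionisable furan-3-ylmethyl ether should be left alone at low temperature.

**Step 6**
Reactants: 11 2-(2,2-dimethylpent-4-en-1-yl)-6,7-dihydro-4H-furo[3,2-c]pyran; 12 methyl acrylate
Product: 13 methyl (E)-6-(6,7-dihydro-4H-furo[3,2-c]pyran-2-yl)-5,5-dimethylhex-2-enoate
Conditions: 12 (5 equiv), second-generation Hoveyda–Grubbs catalyst RuCl2(H2IMes)(=CH–C6H4-2-OiPr) (3 mol %), CH2Cl2, 40 °C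
Reagents that add atoms: none
Why: Olefin cross-metathesis of an unhindered terminal alkene with excess acrylate is selective for the cross product and for the E enoate, and furans and ethers are tolerated by the ruthenium carbene.

**Step 7**
Reactants: 13 methyl (E)-6-(6,7-dihydro-4H-furo[3,2-c]pyran-2-yl)-5,5-dimethylhex-2-enoate
Product: 16 methyl 2,2-dimethylindane-4-carboxylate fused across C5–C6 to a dihydropyran ring (isochroman; C5–CH2CH2–O–CH2–C6), via oxanorbornene cycloadduct 14 (not isolated), via ring-opened cyclohexadienol 15 (not isolated)
Conditions: Me2AlCl (1.5 equiv), CH2Cl2, −78 °C → rt; then TsOH·H2O (3 equiv), 0 → 40 °C, same pot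
Reagents that add atoms: none
Why: Me2AlCl lowers the enoate LUMO so that the electron-rich trialkylfuran adds across its 2,5-positions in an intramolecular [4+2]; the closest known reaction type is the Lewis-acid-promoted intramolecular Diels–Alder reaction of a furan with a tethered enoate followed by dehydrative aromatisation of the 7-oxanorbornene. The cyclopentane closes in the fused mode through the CH2–CMe2–CH2 tether, whose gem-dimethyl group favours the folded rotamer, and the six-membered carbocycle is the cycloaddition ring itself. Acid then ionises the tertiary allylic C7a–O bond of 14, loss of the C3a proton gives dienol 15, and ionisation of its C5 carbinol to an arenium ion with loss of the ester-activated C4 proton gives the benzene. Because the cycloaddition is reversible, this irreversible loss of water is what should carry the sequence to completion. The four stereocentres of 14 (tether exo, ester endo, racemic) are all destroyed, so no stereocontrol is needed. The one selectivity required, CO2Me on C4 next to the two-carbon arm, is fixed by the tether, which can only deliver the enoate β-carbon to the furan carbon that carries it.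

**Step 8**
Reactants: 16 methyl 2,2-dimethylindane-4-carboxylate fused across C5–C6 to a dihydropyran ring
Product: 18 lactone of 6-(chloromethyl)-5-(2-hydroxyethyl)-2,2-dimethylindane-4-carboxylic acid, via methyl 6-(chloromethyl)-5-(2-hydroxyethyl)-2,2-dimethylindane-4-carboxylate 17 (not isolated)
Conditions: BCl3 (1.2 equiv), CH2Cl2, −78 → 0 °C; H2O; then TsOH·H2O (10 mol %), ClCH2CH2Cl, 60 °C
Reagents that add atoms: boron trichloride, ClB(Cl)Cl
Why: BCl3 cleaves the benzylic C–O bond of the cyclic ether with delivery of chloride to the C6 benzylic carbon (Lewis-acid ether cleavage), and the freed 2-hydroxyethyl arm is then captured by the ortho ester at C4 in an acid-catalysed lactonisation that removes the alcohol before it can re-close onto the benzylic chloride.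

**Step 9**
Reactants: 18 lactone of 6-(chloromethyl)-5-(2-hydroxyethyl)-2,2-dimethylindane-4-carboxylic acid
Product: 20 [5-(2-chloroethyl)-6-(chloromethyl)-2,2-dimethylindan-4-yl]methanol, via 5-(2-chloroethyl)-6-(chloromethyl)-2,2-dimethylindane-4-carbonyl chloride 19 (not isolated)
Conditions: SOCl2 (neat), ZnCl2 (10 mol %), 70 °C; evaporate; then NaBH4, THF, 0 °C
Reagents that add atoms: thionyl chloride, O=S(Cl)Cl
Why: ZnCl2-assisted chloride attack at the O–CH2 carbon with conversion of the carboxylate to the acyl chloride is the standard opening of a dihydroisocoumarin-type lactone to a 2-(2-chloroethyl)aroyl chloride, and NaBH4 reduces the acyl chloride to the primary alcohol far faster than it attacks benzylic or alkyl chlorides (chemoselective hydride reduction).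

**Step 10**
Reactants: 20 [5-(2-chloroethyl)-6-(chloromethyl)-2,2-dimethylindan-4-yl]methanol
Product: 21 [5-(2-chloroethyl)-6-(chloromethyl)-2,2-dimethylindan-4-yl]methyl acetate
Conditions: Ac2O, iPr2NEt, DMAP (5 mol %), CH2Cl2, 0 °C
Reagents that add atoms: acetic anhydride, CC(=O)OC(C)=O
Why: DMAP-catalysed acylation of a primary alcohol with Ac2O is fast at 0 °C, and the hindered tertiary amine should neither quaternise the benzylic chloride nor generate an alkoxide that could close onto the chloroethyl arm.

**Step 11**
Reactants: 21 [5-(2-chloroethyl)-6-(chloromethyl)-2,2-dimethylindan-4-yl]methyl acetate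
Product: 22 [4-(acetoxymethyl)-5-(2-chloroethyl)-2,2-dimethylindan-6-yl]methyl butanoate (CNP0321917.0)
Conditions: PrCO2Na (1.2 equiv), DMF, 40 °C
Reagents that add atoms: sodium butanoate, CCCC(=O)[O-].[Na+]
Why: Carboxylate SN2 displacement in a dipolar aprotic solvent takes place at the benzylic chloride much faster than at the primary 2-arylethyl chloride, and butanoate is too weak a base to eliminate HCl or to exchange with the acetate.

**Compound list**
1 | 2-methylfuran-3-carboxylic acid | Cc1occc1C(=O)O | starting material
2 | formaldehyde | C=O | starting material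
3 | lithium 2-(lithiomethyl)furan-3-carboxylate | [Li]Cc1occc1C(=O)O[Li] | intermediate
4 | 2-(2-hydroxyethyl)furan-3-carboxylic acid | OCCc1occc1C(=O)O | intermediate
5 | 6,7-dihydro-4H-furo[3,2-c]pyran-4-one | O=C1OCCc2occc12 | intermediate
6 | 2-[3-(hydroxymethyl)furan-2-yl]ethanol | OCCc1occc1CO | intermediate
7 | 6,7-dihydro-4H-furo[3,2-c]pyran | C1OCCc2occc12 | intermediate
8 | 2,2-dimethylpent-4-enal | C=CCC(C)(C)C=O | starting material
9 | 2-lithio-6,7-dihydro-4H-furo[3,2-c]pyran | [Li]c1cc2COCCc2o1 | intermediate
10 | 1-(6,7-dihydro-4H-furo[3,2-c]pyran-2-yl)-2,2-dimethylpent-4-en-1-ol (racemic) | C=CCC(C)(C)C(O)c1cc2COCCc2o1 | intermediate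
11 | 2-(2,2-dimethylpent-4-en-1-yl)-6,7-dihydro-4H-furo[3,2-c]pyran | C=CCC(C)(C)Cc1cc2COCCc2o1 | intermediate
12 | methyl acrylate | C=CC(=O)OC | starting material
13 | methyl (E)-6-(6,7-dihydro-4H-furo[3,2-c]pyran-2-yl)-5,5-dimethylhex-2-enoate | COC(=O)/C=C/CC(C)(C)Cc1cc2COCCc2o1 | intermediate
14 | oxanorbornene cycloadduct of 13 (oxygen bridge between the former furan C2 and C5, cyclopentane fused on the C7a–C3a bond with the tether exo, CO2Me endo; racemic, one enantiomer drawn) | COC(=O)[C@H]1[C@@H]2CC(C)(C)C[C@@]23C=C4COCC[C@@]14O3 | intermediate
15 | ring-opened cyclohexadienol (C5 tertiary alcohol, C4–H bearing CO2Me, C3a=C7a and C6=C7 double bonds; racemic, one enantiomer drawn) | COC(=O)[C@H]1C2=C(CC(C)(C)C2)C=C3COCC[C@@]13O | intermediate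
16 | methyl 2,2-dimethylindane-4-carboxylate fused across C5–C6 to a dihydropyran ring (cyclic ether of the 5-(2-hydroxyethyl)-6-(hydroxymethyl) compound) | COC(=O)c1c2CC(C)(C)Cc2cc3COCCc13 | intermediate
17 | methyl 6-(chloromethyl)-5-(2-hydroxyethyl)-2,2-dimethylindane-4-carboxylate | COC(=O)c1c2CC(C)(C)Cc2cc(CCl)c1CCO | intermediate
18 | lactone of 6-(chloromethyl)-5-(2-hydroxyethyl)-2,2-dimethylindane-4-carboxylic acid (C4–CO–O–CH2CH2–C5) | O=C1OCCc2c(CCl)cc3CC(C)(C)Cc3c12 | intermediate
19 | 5-(2-chloroethyl)-6-(chloromethyl)-2,2-dimethylindane-4-carbonyl chloride | O=C(Cl)c1c2CC(C)(C)Cc2cc(CCl)c1CCCl | intermediate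
20 | [5-(2-chloroethyl)-6-(chloromethyl)-2,2-dimethylindan-4-yl]methanol | OCc1c2CC(C)(C)Cc2cc(CCl)c1CCCl | intermediate
21 | [5-(2-chloroethyl)-6-(chloromethyl)-2,2-dimethylindan-4-yl]methyl acetate | CC(=O)OCc1c2CC(C)(C)Cc2cc(CCl)c1CCCl | intermediate
22 | [4-(acetoxymethyl)-5-(2-chloroethyl)-2,2-dimethylindan-6-yl]methyl butanoate | CCCC(=O)OCc1cc2c(c(COC(C)=O)c1CCCl)CC(C)(C)C2 | target

Total step count: 11
Longest linear sequence: 11 steps (1 → 22; 2, 8 and 12 are purchased)

**Steps most likely to fail**

1. Step 7. The cycloaddition is reversible and the enoate is only a moderate dienophile, so the open form may persist while the Lewis acid slowly degrades the electron-rich furan before aromatisation can pull the equilibrium. The fallback sets out from 11 and comes back at 16. Cross-metathesis of 11 with (E)-but-2-enal under the same ruthenium catalyst should give the (E)-enal F1, a markedly better dienophile. Me2AlCl at −78 °C followed by TsOH·H2O should take it through the oxanorbornene aldehyde F2 and the cyclohexadienol aldehyde F3 to the aryl aldehyde F4. Oxidative esterification (I2, KOH, MeOH, 0 °C) then converts the aldehyde into 16.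

2. Step 8. After the C–O cleavage the chloro alcohol may re-close onto the benzylic chloride faster than it lactonises onto the hindered ester, or BCl3 may demethylate the ester and give mixtures. The fallback sets out from 16 and comes back at 19. SN2 demethylation with LiI in pyridine at reflux gives the carboxylic acid F5. In SOCl2 with ZnCl2 it becomes the acyl chloride F6, which acylates the ether oxygen intramolecularly through a six-membered acyloxonium ion. Chloride then opens the benzylic C–O bond to give lactone 18 in the flask, and the same reagent opens 18 to 19, which is reduced as in step 9.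

3. Step 5. The furan may be protonated and oligomerise, or the furan-3-ylmethyl ether may be ionised and reduced, before the carbinol is deoxygenated. The fallback sets out from 10 and comes back at 11, and uses a radical in place of a cation. NaH, CS2 and then MeI give the S-methyl xanthate F7, and Bu3SnH with AIBN in toluene at 90 °C (Barton–McCombie deoxygenation) gives 11. The furfuryl radical has only 4-exo or 5-endo modes open towards the alkene, and no β-hydrogen is available for thermal xanthate elimination.

**Further compounds**
F1 | step 7 | (E)-6-(6,7-dihydro-4H-furo[3,2-c]pyran-2-yl)-5,5-dimethylhex-2-enal | O=C/C=C/CC(C)(C)Cc1cc2COCCc2o1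
F2 | step 7 | oxanorbornene aldehyde (aldehyde analogue of 14, racemic) | O=C[C@H]1[C@@H]2CC(C)(C)C[C@@]23C=C4COCC[C@@]14O3
F3 | step 7 | cyclohexadienol aldehyde (aldehyde analogue of 15, racemic) | O=C[C@H]1C2=C(CC(C)(C)C2)C=C3COCC[C@@]13O
F4 | step 7 | 2,2-dimethylindane-4-carbaldehyde fused across C5–C6 to the dihydropyran ring (aldehyde analogue of 16) | O=Cc1c2CC(C)(C)Cc2cc3COCCc13
F5 | step 8 | 2,2-dimethylindane-4-carboxylic acid fused across C5–C6 to the dihydropyran ring (acid of 16) | OC(=O)c1c2CC(C)(C)Cc2cc3COCCc13
F6 | step 8 | acyl chloride of F5 | O=C(Cl)c1c2CC(C)(C)Cc2cc3COCCc13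
F7 | step 5 | O-[1-(6,7-dihydro-4H-furo[3,2-c]pyran-2-yl)-2,2-dimethylpent-4-en-1-yl] S-methyl carbonodithioate (racemic) | C=CCC(C)(C)C(OC(=S)SC)c1cc2COCCc2o1
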